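1. In a one-step world, first order in L with all else held fixed, L loses the same fraction of itself in each equal stretch of time. A flask is then read by counting halvings: the fraction of L left is 0.5 raised to the count.

2. You asked for a quick number. This is what we had.

| flask | L | X | Z | temperature | remark | time |
|---|---|---|---|---|---|---|
| Tuesday's | 0.011 M | 1.7 equiv | 0.14 mol% | 55 °C | run made earlier |  |
| Saturday's | 0.011 M | 3.2 equiv | 0.14 mol% | 70 °C | run made earlier |  |
| gamma | 0.011 M | 5.00 equiv | 0.14 mol% | 70 °C |  | 8.0 h |
| theta | 0.011 M | 2.50 equiv | 0.14 mol% | 70 °C |  | 12 h |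

| Tuesday's: time / h | Tuesday's: D / % | Saturday's: time / h | Saturday's: D / % |
|---|---|---|---|
| 0.833 | 2.4 | 0.667 | 1.7 |
| 3.00 | 0.1 | 1.00 | 3.1 |
| 5.00 | 4.6 | 1.50 | 5.8 |
| 8.00 | 9.6 | 2.50 | 8.0 |
| 10.0 | 11.6 | 4.00 | 12.5 |
| 12.0 | 13.0 | 6.00 | 18.2 |
| 15.0 | 16.1 | 8.00 | 22.7 |

(each reading ± 1 percentage point)

- the analysis behind the earlier runs scatters by 1 percentage point, standard deviation

1. which one finishes higher in amount of D, in percent of the L charged ("neither" within 2 percentage points) (gamma / theta / neither)
2. amount of D at the end, in percent of the L charged, gamma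
3. amount of D at the end, in percent of the L charged, theta

3. Saturday's last reading gave 21.5 h. I called this the halving time of L, the hours per halving at that run's pace. The reading at 4.00 h gave 20.8 h, so the pace held.

4. Tuesday's last reading gave 59.2 h, longer by a factor 2.75. With X in proportion, 1.88 of that factor was X, and 1.46 remained for going from 55 °C to 70 °C. The rule of thumb, a factor 2 per 10 °C, asks 2.83 for that step. The whole factor 2.75 stands nearer that, so I read the runs as zero order in X, with the scatter of two runs on that reading.

5. Gamma then counted 0.371 halvings and theta 0.557. That put my estimate of D at 22.7% for gamma and 32.0% for theta. I said theta, higher by 9.3 percentage points.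

6. Your forecast differed: gamma, with 34% for gamma and 27% for theta, “Assuming the usual first order in X”. Its gamma figure lies close to Saturday's last reading scaled with the X charged, which is 35.5%.

7. The flasks have been run. Here is the scheme behind them; J, G and Q are forms of the catalyst.

    G → Z + D (k = 1.00 min⁻¹, Ea = 92.0 kJ mol⁻¹)
    L + Z ⇌ J (K = 210 M⁻¹, k = 87.0 M⁻¹ min⁻¹, Ea = 45.0 kJ mol⁻¹, ΔH = −38.0 kJ mol⁻¹)
    Z ⇌ Q (K = 1.60, k = 5.60 × 10⁻⁴ min⁻¹, Ea = 117 kJ mol⁻¹, ΔH = −44.0 kJ mol⁻¹)
    X + J → G (k = 93.0 M⁻¹ min⁻¹, Ea = 36.0 kJ mol⁻¹)
    (constants at 70 °C)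

Theta finished higher, at 31.8% against 25.1% for gamma. In gamma at 3.71 h, J fell back at 0.083 of the rate at which it went on with X to G. So nearly all of that J went on. Averaged over each run, the final D of the flasks gave halving times of 19.2 h for gamma and 21.8 h for theta, against my 21.5 h from Saturday's run. For the neighbour of gamma with 0.35 mol% of Z, at the same 8.0 h, I divided my halving time by the loading ratio 2.50. That gave 8.61 h and an estimated D of 47.5%, and that flask stood at 54.9%.

(The earlier runs and the new flask come from a simulation with made-up constants, and the scatter is random.)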